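**Strategy.** The flavone is disconnected at the two bonds that flank the C2=C3 bond of ring C: O1–C2 and C3–C1'' (the prenyl CH2). One platinum-catalysed operation on an open-chain diaryl ynone should close ring C through a ring A ether oxygen and pass that oxygen's 1,1-dimethylallyl group to C3 with allylic transposition, so the chromone core and the 3-prenyl group arise together. The precursor is an ynone whose ring A carries three identical 2-methylbut-3-en-2-yl ethers (the para one serves as a protecting group and avoids a selective mono-protection) and whose ring B hydroquinone is masked as two triisopropylsilyl ethers.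

Key step: step 9

Remark on the chemistry: the ring A oxygen para to the carbonyl is carried as a third 2-methylbut-3-en-2-yl ether, so that all three hydroxyls of the aldehyde are etherified in one operation. It cannot reach the alkyne and should leave under the same mild acid as the C5 ether. 3-Chloro-3-methylbut-1-yne is taken as a purchased reagent, and three molecules of it enter compound 3. All aryl 2-methylbut-3-en-2-yl ethers (4, 12, 13, 15) are to be kept at or below 50 °C to avoid aromatic Claisen shifts.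

**Ring A aldehyde**

Step 1
Reactants: 1 2,4,6-trihydroxybenzaldehyde; 2 3-chloro-3-methylbut-1-yne (three equivalents are incorporated)
Product: 3 2,4,6-tris(2-methylbut-3-yn-2-yloxy)benzaldehyde
Conditions: 2 (4.5 equiv), CuCl2·2H2O (5 mol%), DBU (5 equiv), MeCN, 0 °C → rt
Reagents that add atoms: 3-chloro-3-methylbut-1-yne (compound 2), CC(C)(Cl)C#C
Why: Copper-catalysed propargylic etherification of phenols (via a copper allenylidene) is the standard route to aryl 1,1-dimethylpropargyl ethers; each of the three hydroxyls takes up one molecule of 2 with loss of HCl, DBU holds all three, including the aldehyde-chelated one, as phenoxides, and the phenoxide attacks the allenylidene at its dimethyl-substituted carbon, so the tertiary propargyl ether results.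

Step 2
Reactants: 3 2,4,6-tris(2-methylbut-3-yn-2-yloxy)benzaldehyde
Product: 4 2,4,6-tris(2-methylbut-3-en-2-yloxy)benzaldehyde
Conditions: H2 (1 atm), Pd/CaCO3 poisoned with Pb(OAc)2, quinoline, EtOAc, rt, stopped after 3 equiv H2
Reagents that add atoms: none
Why: Lindlar semi-hydrogenation should stop the three terminal alkynes at the vinyl stage while the aryl aldehyde and the aryl ethers are untouched.

**Ring B alkyne**

Step 3
Reactants: 5 2-methoxybenzene-1,4-diol
Product: 6 2-methoxy-1,4-bis(triisopropylsilyloxy)benzene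
Conditions: TIPSCl (2.4 equiv), imidazole (5 equiv), DMF, rt, argon
Reagents that add atoms: chlorotriisopropylsilane, CC(C)[Si](Cl)(C(C)C)C(C)C
Why: Imidazole-promoted O-silylation of phenols is routine and blocks oxidation of the hydroquinone to the quinone.

Step 4
Reactants: 6 2-methoxy-1,4-bis(triisopropylsilyloxy)benzene
Product: 7 1-iodo-4-methoxy-2,5-bis(triisopropylsilyloxy)benzene
Conditions: NIS (1.05 equiv), TFA (10 mol%), MeCN, 0 °C → rt, dark
Reagents that add atoms: N-iodosuccinimide, O=C1CCC(=O)N1I
Why: Electrophilic aromatic iodination of a 1,2,4-trioxygenated benzene should go to the position para to the methoxy group and ortho to one silyloxy group, which is the most activated open site (the site at which 1,2,4-trimethoxybenzene reacts).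

Step 5
Reactants: 7 1-iodo-4-methoxy-2,5-bis(triisopropylsilyloxy)benzene; 8 ethynyltrimethylsilane
Product: 9 {[4-methoxy-2,5-bis(triisopropylsilyloxy)phenyl]ethynyl}trimethylsilane
Conditions: 8 (1.5 equiv), PdCl2(PPh3)2 (3 mol%), CuI (5 mol%), Et3N/THF, 45 °C
Reagents that add atoms: none
Why: Sonogashira coupling of an aryl iodide with a silyl-capped acetylene is reliable even on an electron-rich, ortho-substituted ring.

Step 6
Reactants: 9 {[4-methoxy-2,5-bis(triisopropylsilyloxy)phenyl]ethynyl}trimethylsilane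
Product: 10 1-ethynyl-4-methoxy-2,5-bis(triisopropylsilyloxy)benzene
Conditions: K2CO3 (0.2 equiv), MeOH/THF 1:1, 0 °C, short reaction time
Reagents that add atoms: none
Why: Base-catalysed methanolysis cleaves the alkynyl C–SiMe3 bond far faster than the hindered triisopropylsilyl aryl ethers on this electron-rich ring.

**Union, key step and end game**

Step 7
Reactants: 10 1-ethynyl-4-methoxy-2,5-bis(triisopropylsilyloxy)benzene; 4 2,4,6-tris(2-methylbut-3-en-2-yloxy)benzaldehyde
Product: 12 rac-3-[4-methoxy-2,5-bis(triisopropylsilyloxy)phenyl]-1-[2,4,6-tris(2-methylbut-3-en-2-yloxy)phenyl]prop-2-yn-1-ol, via lithium arylacetylide 11 (not isolated)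
Conditions: n-BuLi (1.05 equiv), THF, −78 °C; then 4, −78 → −20 °C; aq. NH4Cl; crude product used directly
Reagents that add atoms: none
Why: 1,2-Addition of a lithium acetylide to an aryl aldehyde is dependable even with two ortho ethers, which have no alpha hydrogens for Wittig shifts; the new carbinol centre forms as a racemate and is erased in step 8.

Step 8
Reactants: 12 rac-3-[4-methoxy-2,5-bis(triisopropylsilyloxy)phenyl]-1-[2,4,6-tris(2-methylbut-3-en-2-yloxy)phenyl]prop-2-yn-1-ol
Product: 13 3-[4-methoxy-2,5-bis(triisopropylsilyloxy)phenyl]-1-[2,4,6-tris(2-methylbut-3-en-2-yloxy)phenyl]prop-2-yn-1-one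
Conditions: MnO2 (activated, 15 equiv), CH2Cl2, rt
Reagents that add atoms: none
Why: MnO2 oxidation of a benzylic, propargylic alcohol proceeds under neutral conditions, which suits the acid-sensitive carbinol and the tertiary allyl ethers.

Step 9
Reactants: 13 3-[4-methoxy-2,5-bis(triisopropylsilyloxy)phenyl]-1-[2,4,6-tris(2-methylbut-3-en-2-yloxy)phenyl]prop-2-yn-1-one
Product: 15 2-[4-methoxy-2,5-bis(triisopropylsilyloxy)phenyl]-3-(3-methylbut-2-en-1-yl)-5,7-bis(2-methylbut-3-en-2-yloxy)-4H-chromen-4-one, via platinated chromenylium oxonium 14 (not isolated)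
Conditions: PtCl2 (10 mol%), CO (1 atm), toluene, 50 °C
Reagents that add atoms: none
Why: Proposed new method: PtCl2 (divalent platinum) should bind the ynone alkyne, after which an ortho ether oxygen of ring A adds anti to the metal at the alkyne carbon remote from the carbonyl, forming O1–C2 and ring C by a 6-endo-dig closure and giving oxonium 14 with a C3–Pt bond; in 14 the atoms O1, C2, C3 and the 2-methylbut-3-en-2-yl group make up a cationic allyl vinyl ether, and a chair-like [3,3] shift (or its tight ion-pair equivalent) should break O1–C, join C3 to the CH2 terminus as C3–C1'' and release PtCl2. The closest known reaction types are the PtCl2-catalysed carboalkoxylation of ortho-alkynylphenyl allyl ethers, which gives 3-allylbenzofurans by 5-endo closure with oxygen-to-carbon allyl transfer, and the electrophile-triggered 6-endo cyclisation of ortho-alkoxyaryl ynones to 3-substituted chromones. No stereocentre is formed. Three selectivities are needed: 6-endo over 5-exo closure, which the carbonyl and the electron-rich ring B secure by making C2 the electrophilic alkyne carbon; attack by a ring A oxygen only, secured because the two ortho ethers are identical, the para ether cannot reach the alkyne, and the hindered silyl ether oxygen of ring B is a poor nucleophile that could close only 5-endo at the carbonyl-bearing carbon; and delivery of the CH2 terminus to C3, which follows from the allylic transposition of the tertiary ether. The temperature is held at 50 °C so that thermal aromatic Claisen shifts of the remaining ethers stay slow.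

Step 10
Reactants: 15 2-[4-methoxy-2,5-bis(triisopropylsilyloxy)phenyl]-3-(3-methylbut-2-en-1-yl)-5,7-bis(2-methylbut-3-en-2-yloxy)-4H-chromen-4-one
Product: 16 5,7-dihydroxy-2-[4-methoxy-2,5-bis(triisopropylsilyloxy)phenyl]-3-(3-methylbut-2-en-1-yl)-4H-chromen-4-one
Conditions: p-TsOH·H2O (0.2 equiv), MeOH/CH2Cl2 3:1, 0 °C → rt
Reagents that add atoms: none
Why: Acid-catalysed SN1 solvolysis of tertiary allylic aryl ethers is facile, methanol in large excess should capture the dimethylallyl cation, and the silyl ethers and the trisubstituted prenyl alkene tolerate dilute sulfonic acid at room temperature.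

Step 11
Reactants: 16 5,7-dihydroxy-2-[4-methoxy-2,5-bis(triisopropylsilyloxy)phenyl]-3-(3-methylbut-2-en-1-yl)-4H-chromen-4-one
Product: 17 2-(2,5-dihydroxy-4-methoxyphenyl)-5,7-dihydroxy-3-(3-methylbut-2-en-1-yl)-4H-chromen-4-one
Conditions: TBAF (2.4 equiv), AcOH (2.4 equiv), THF, 0 °C, argon; aq. NH4Cl
Reagents that add atoms: none
Why: Fluoride cleaves aryl silyl ethers rapidly, and the acetic acid buffer with exclusion of air should protect the freed hydroquinone of ring B from oxidation.

**Compound list**

1 | 2,4,6-trihydroxybenzaldehyde | O=Cc1c(O)cc(O)cc1O | starting material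
2 | 3-chloro-3-methylbut-1-yne | CC(C)(Cl)C#C | starting material
3 | 2,4,6-tris(2-methylbut-3-yn-2-yloxy)benzaldehyde | O=Cc1c(OC(C)(C)C#C)cc(OC(C)(C)C#C)cc1OC(C)(C)C#C | intermediate
4 | 2,4,6-tris(2-methylbut-3-en-2-yloxy)benzaldehyde | O=Cc1c(OC(C)(C)C=C)cc(OC(C)(C)C=C)cc1OC(C)(C)C=C | intermediate
5 | 2-methoxybenzene-1,4-diol (2-methoxyhydroquinone) | COc1cc(O)ccc1O | starting material
6 | 2-methoxy-1,4-bis(triisopropylsilyloxy)benzene | COc1cc(O[Si](C(C)C)(C(C)C)C(C)C)ccc1O[Si](C(C)C)(C(C)C)C(C)C | intermediate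
7 | 1-iodo-4-methoxy-2,5-bis(triisopropylsilyloxy)benzene | COc1cc(O[Si](C(C)C)(C(C)C)C(C)C)c(I)cc1O[Si](C(C)C)(C(C)C)C(C)C | intermediate
8 | ethynyltrimethylsilane | C#C[Si](C)(C)C | starting material
9 | {[4-methoxy-2,5-bis(triisopropylsilyloxy)phenyl]ethynyl}trimethylsilane | COc1cc(O[Si](C(C)C)(C(C)C)C(C)C)c(C#C[Si](C)(C)C)cc1O[Si](C(C)C)(C(C)C)C(C)C | intermediate
10 | 1-ethynyl-4-methoxy-2,5-bis(triisopropylsilyloxy)benzene | COc1cc(O[Si](C(C)C)(C(C)C)C(C)C)c(C#C)cc1O[Si](C(C)C)(C(C)C)C(C)C | intermediate
11 | lithium [4-methoxy-2,5-bis(triisopropylsilyloxy)phenyl]acetylide | COc1cc(O[Si](C(C)C)(C(C)C)C(C)C)c(C#C[Li])cc1O[Si](C(C)C)(C(C)C)C(C)C | intermediate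
12 | rac-3-[4-methoxy-2,5-bis(triisopropylsilyloxy)phenyl]-1-[2,4,6-tris(2-methylbut-3-en-2-yloxy)phenyl]prop-2-yn-1-ol (racemic) | C=CC(C)(C)Oc1cc(OC(C)(C)C=C)cc(OC(C)(C)C=C)c1C(O)C#Cc1cc(O[Si](C(C)C)(C(C)C)C(C)C)c(OC)cc1O[Si](C(C)C)(C(C)C)C(C)C | intermediate
13 | 3-[4-methoxy-2,5-bis(triisopropylsilyloxy)phenyl]-1-[2,4,6-tris(2-methylbut-3-en-2-yloxy)phenyl]prop-2-yn-1-one | C=CC(C)(C)Oc1cc(OC(C)(C)C=C)cc(OC(C)(C)C=C)c1C(=O)C#Cc1cc(O[Si](C(C)C)(C(C)C)C(C)C)c(OC)cc1O[Si](C(C)C)(C(C)C)C(C)C | intermediate
14 | 3-(dichloroplatinio)-1-(2-methylbut-3-en-2-yl)chromen-4-one-1-ium zwitterion bearing the ring B aryl at C2 and 2-methylbut-3-en-2-yloxy groups at C5 and C7 | C=CC(C)(C)[O+]1C(c3cc(O[Si](C(C)C)(C(C)C)C(C)C)c(OC)cc3O[Si](C(C)C)(C(C)C)C(C)C)=C([Pt-](Cl)Cl)C(=O)c2c(OC(C)(C)C=C)cc(OC(C)(C)C=C)cc21 | intermediate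
15 | 2-[4-methoxy-2,5-bis(triisopropylsilyloxy)phenyl]-3-(3-methylbut-2-en-1-yl)-5,7-bis(2-methylbut-3-en-2-yloxy)-4H-chromen-4-one | C=CC(C)(C)Oc1cc(OC(C)(C)C=C)cc2oc(-c3cc(O[Si](C(C)C)(C(C)C)C(C)C)c(OC)cc3O[Si](C(C)C)(C(C)C)C(C)C)c(CC=C(C)C)c(=O)c12 | intermediate
16 | 5,7-dihydroxy-2-[4-methoxy-2,5-bis(triisopropylsilyloxy)phenyl]-3-(3-methylbut-2-en-1-yl)-4H-chromen-4-one | COc1cc(O[Si](C(C)C)(C(C)C)C(C)C)c(-c2oc3cc(O)cc(O)c3c(=O)c2CC=C(C)C)cc1O[Si](C(C)C)(C(C)C)C(C)C | intermediate
17 | 2-(2,5-dihydroxy-4-methoxyphenyl)-5,7-dihydroxy-3-(3-methylbut-2-en-1-yl)-4H-chromen-4-one | COc1cc(O)c(-c2oc3cc(O)cc(O)c3c(=O)c2CC=C(C)C)cc1O | target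

**Totals**

Total step count: 11. Longest linear sequence: 9 steps (steps 3 to 11, from compound 5).

**Steps most likely to fail**

1. Step 9. The migrating group may ionise before or instead of its transfer, so that ring C closes without the C3–C1'' bond, or the allyl cation returns through the wrong terminus or to ring A; the vinyl groups may also tie up the catalyst. Fallback (known chemistry), setting out from 13 and rejoining at 16, so that steps 9 and 10 are replaced: pyrrolidine in EtOH at rt should add in conjugate fashion to give the enaminone 3-[4-methoxy-2,5-bis(triisopropylsilyloxy)phenyl]-3-(pyrrolidin-1-yl)-1-[2,4,6-tris(2-methylbut-3-en-2-yloxy)phenyl]prop-2-en-1-one F1 (alkene geometry immaterial). Buffered hydrolysis (AcOH/NaOAc, aqueous THF, rt) should give the 1,3-diketone 1-[4-methoxy-2,5-bis(triisopropylsilyloxy)phenyl]-3-[2,4,6-tris(2-methylbut-3-en-2-yloxy)phenyl]propane-1,3-dione F2. C-alkylation with prenyl bromide (K2CO3, acetone, rt) should give the racemic, configurationally labile 2-(3-methylbut-2-en-1-yl)-1,3-diketone F3. p-TsOH in MeOH should then remove the three tertiary allyl ethers, and a freed ortho hydroxyl of ring A should cyclodehydrate onto the ring B ketone to give 16. The silyl ether at the ring B ortho oxygen prevents the alternative closure.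

2. Step 1. Etherification may stall at the hydrogen-bonded, hindered ortho hydroxyl and leave mixtures of partly alkylated aldehydes. Fallback, setting out from 2 and rejoining at 4, so that steps 1 and 2 are replaced: purchased benzene-1,3,5-triol F4, which has no chelated hydroxyl, should be etherified with three equivalents of 2 under the same copper catalysis to give 1,3,5-tris(2-methylbut-3-yn-2-yloxy)benzene F5. Semi-hydrogenation over Pd/CaCO3 poisoned with Pb(OAc)2 should give 1,3,5-tris(2-methylbut-3-en-2-yloxy)benzene F6. Lithiation between two alkoxy groups (n-BuLi, TMEDA, THF, 0 °C) should give 2,4,6-tris(2-methylbut-3-en-2-yloxy)phenyllithium F7, which is formylated with DMF to give 4. The ethers have no alpha hydrogens, so Wittig shifts are excluded.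

3. Step 10. The liberated dimethylallyl cation may re-add to C6 or C8 of ring A, or the acid may hydrate the C3 prenyl alkene. Fallback, setting out from 15 and rejoining at 16: Pd(PPh3)4 (5 mol%) and morpholine in THF at rt, where zerovalent palladium should ionise the two tertiary allyl aryl ethers to allylpalladium complexes that morpholine captures, so no free carbocation or acid is present. This fallback makes no new compound.

**Further compounds**

F1 | step 9 | 3-[4-methoxy-2,5-bis(triisopropylsilyloxy)phenyl]-3-(pyrrolidin-1-yl)-1-[2,4,6-tris(2-methylbut-3-en-2-yloxy)phenyl]prop-2-en-1-one (alkene geometry not defined) | C=CC(C)(C)Oc1cc(OC(C)(C)C=C)cc(OC(C)(C)C=C)c1C(=O)C=C(N1CCCC1)c1cc(O[Si](C(C)C)(C(C)C)C(C)C)c(OC)cc1O[Si](C(C)C)(C(C)C)C(C)C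
F2 | step 9 | 1-[4-methoxy-2,5-bis(triisopropylsilyloxy)phenyl]-3-[2,4,6-tris(2-methylbut-3-en-2-yloxy)phenyl]propane-1,3-dione | C=CC(C)(C)Oc1cc(OC(C)(C)C=C)cc(OC(C)(C)C=C)c1C(=O)CC(=O)c1cc(O[Si](C(C)C)(C(C)C)C(C)C)c(OC)cc1O[Si](C(C)C)(C(C)C)C(C)C
F3 | step 9 | rac-1-[4-methoxy-2,5-bis(triisopropylsilyloxy)phenyl]-2-(3-methylbut-2-en-1-yl)-3-[2,4,6-tris(2-methylbut-3-en-2-yloxy)phenyl]propane-1,3-dione (racemic) | C=CC(C)(C)Oc1cc(OC(C)(C)C=C)cc(OC(C)(C)C=C)c1C(=O)C(CC=C(C)C)C(=O)c1cc(O[Si](C(C)C)(C(C)C)C(C)C)c(OC)cc1O[Si](C(C)C)(C(C)C)C(C)C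
F4 | step 1 | benzene-1,3,5-triol (purchased input of the fallback) | Oc1cc(O)cc(O)c1
F5 | step 1 | 1,3,5-tris(2-methylbut-3-yn-2-yloxy)benzene | C#CC(C)(C)Oc1cc(OC(C)(C)C#C)cc(OC(C)(C)C#C)c1
F6 | step 1 | 1,3,5-tris(2-methylbut-3-en-2-yloxy)benzene | C=CC(C)(C)Oc1cc(OC(C)(C)C=C)cc(OC(C)(C)C=C)c1
F7 | step 1 | 2,4,6-tris(2-methylbut-3-en-2-yloxy)phenyllithium | [Li]c1c(OC(C)(C)C=C)cc(OC(C)(C)C=C)cc1OC(C)(C)C=C
F0 | step 10 | none | none
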